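Atom numbers refer to the target throughout: ring A is C1 (O‑angeloyl), C2=C3 (CH3 on C3), C4 (OAc), C5 (CH2), C6; the chain is C7 (CH3), C8 (CH2), C9 (OAc), C10=C11 (two CH3).

## The problem

The target is a bisabolane‑type triester: one cyclohexene (ring A) carrying an acyclic C7–C11 chain at C6, so no ring fusion helps and the ring–chain junction C6–C7 must be built with control over one cyclic and one acyclic stereocentre. Five stereocentres are present (1S, 4R, 6S, 7R, 9R); C1–O is trans to the C6 chain, C4–O is cis to C1–O, and C9 is a remote carbinol. C1 is next to C6 and can direct bond formation there, and through a stereospecific step also at C7. C9 is insulated by the C8 methylene and must come from an enantioselective reagent, and C4 is best set last by reagent‑controlled reduction of a C4 ketone. All three oxygen functions are secondary allylic esters. C1–O and C4–O flank C2=C3, a 1,4‑dioxygenated ene that can ionise or eliminate towards an aromatic ring, and C9–O sits beside the isobutenyl group. The angelate isomerises to the tiglate under base, nucleophiles or heat, so the esters go on at the end and the angelate last. Because two hydroxyls become acetates and one an angelate, C1–OH must stay distinguishable from C4–OH and C9–OH. The enabling feature is the unit C5–C6–C7: the ring methylene C5 and the methyl‑bearing C7 are both attached to C6, so a bond between C5 and C7 gives a cyclopropane fused to ring A whose C5–C7 bond can later be exchanged for C7–CH3. C4, next to C5, can be the ketone that first makes C5 a carbenoid carbon and then activates that cyclopropane.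

## Retrosynthesis

**Ester C–O bonds (25 to 19).** The angelate is cut first, giving alcohol 22 and angelic acid 23, so that the isomerisable ester meets no further reagent. The two acetates are cut together, giving diol 20, because C4–OH and C9–OH carry the same acyl group. This fixes the protecting groups: a triethylsilyl ether at C9 (19), removable beside the tert‑butyldimethylsilyl ether at C1 (21). The forward steps must avoid acid strong enough to ionise the allylic positions.

**C4–H bond (19 to 18).** Cutting C4–H leads to enone 18. The alternative, carrying a C4 stereocentre through the ring construction, would put a second oxygen next to the carbenoid carbon. A ketone at C4 is exactly what the ring construction delivers. The reduction must be 1,2‑selective and must place hydride on the face cis to the chain, against the ring's preference for axial attack; a chiral oxazaborolidine is asked to do this.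

**C2=C3, C3–CH3 and C5–CO2CH3 (18 to 14).** The enone is traced through silyl enol ether 17 and ketone 16 to the methylated β‑keto ester 15 and on to 14. The ester on C5 is kept as long as it is useful: it lets a dianion be methylated only at C3, which a plain ketone with two α‑methylenes could not guarantee. After its removal, the tetrasubstituted C3=C4 enol ether is the thermodynamic one, so dehydrogenation falls at C2=C3.

**C7–CH3 bond (14 to 13).** Cutting the methyl group from C7 and joining C7 to C5 gives cyclopropane 13. Against a conjugate addition of a chain nucleophile to a cyclohexenone, this cut makes C7 the product of an SN2 inversion at a centre whose configuration was fixed by an alkene geometry. The forward step needs the double activation by ketone and ester on C5.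

**C5–C6 and C5–C7 bonds (13 to 12, key step).** Both bonds are cut at once, back to the (Z)‑α‑diazo‑β‑keto ester 12. The precursor is acyclic and has only two stereocentres, C1 and C9, and these are far apart. The carbenoid must add to the alkene rather than insert into C1–H, and must add to the face anti to the C1 silyloxy group; the Z geometry serves both the endo placement of C8 and the allylic strain that fixes the face.

**Diazo group and C4–C5 bond (12 to 9 + 10).** Diazo transfer leads back to β‑keto ester 11, and a Claisen cut of C4–C5 to methyl ester 9 and methyl acetate 10. A two‑carbon extension of an ester is shorter than any route through an acid or aldehyde.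

**Z alkene and C1–H (9 to 6).** The Z alkene comes from alkyne 8 by semihydrogenation, the silyl ether from alcohol 7, and the C1 carbinol from ynone 6 by asymmetric transfer hydrogenation. This was preferred to a direct asymmetric alkynylation of methyl 4‑oxobutanoate, where a zinc alkoxide γ to a methyl ester would lactonise and the unbranched aldehyde would enolise; alkynyl ketones are among the best substrates for transfer hydrogenation.

**C1–C6 bond (6 to 4 + 5).** The ynone is cut between carbonyl and alkyne into terminal alkyne 4 and the commercial acid chloride 5. The coupling is catalytic and tolerates the ester.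

**C8–C9 bond (4 to 1 + 2).** Silyl ether 4 comes from homopropargylic alcohol 3, and 3 from 3‑methylbut‑2‑enal 1 and allenylboronate 2 by catalytic asymmetric propargylation. This sets C9 in the first step from two commercial compounds.

## Roads not taken

**Alternative 1:** Ring A is cut at C5–C6 and C1–C2. The lithium enolate of δ‑lactone A1 (LiN(iPr)2) would add through C6 to enone A2 anti to the C7 methyl group; with KOtBu the derived methyl ketone enolate would attack the lactone carbonyl, closing ring A and opening the lactone to dione A3.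
- Merits: the C6/C7 relationship comes from alkylation of a cyclic enolate trans to a ring substituent, the C7/C9 relationship is locked in the lactone, and there is no diazo compound and no transition metal. In reagent cost and safety this road is better than the chosen one, and it is its equal for the C6/C7 pair.
- Weak points: A3 has oxygen at C1 and C3, whereas the target needs oxygen at C1 and C4 and carbon at C3. The two carbonyls of a 4‑substituted cyclohexane‑1,3‑dione are hard to tell apart. After methyl addition with carbonyl transposition, C4 would still need a γ‑oxygenation with no nearby control element, and C1 a stereoselective reduction. Lactone enolates also add poorly to A2, which polymerises.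
- Against this the chosen plan sets a ring that arrives with oxygen already at C1 and C4, the C1 configuration in place and C3 addressed regiospecifically.

**Alternative 2:** The cut is C2=C3. The second‑generation Grubbs catalyst (H2IMes)(PCy3)Cl2Ru=CHPh would join the propenyl group on C1 and the isopropenyl group on C4 of acyclic diene A4, giving cyclohexenol A5.
- Merits: A5 has all five stereocentres and three differentiated oxygens (free C1–OH, C4 silyl ether, C9 acetate), so only angeloylation, desilylation and acetylation remain. This end‑game is clearly shorter than the ten steps that follow the key step of the chosen plan.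
- Weak points: A4 is an acyclic array of five stereocentres, whose contiguous C1/C6/C7 triad must come from reagent‑controlled allylborations with a chain‑bearing allylboron reagent and no cyclic control over C6/C7. The metathesis must form a trisubstituted alkene from a 1,1‑ and a 1,2‑disubstituted alkene, each next to an allylic oxygen. The isobutenyl group at C10=C11 is a third metathesis partner that can close a seven‑membered ring with the C1 propenyl group.
- The chosen plan answers with a stereospecific construction of C6/C7 and a ring closure that has no competing alkene partner; the total length is likely similar once the synthesis of A4 is counted.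

**Alternative 3:** The cut is C1–C6 together with C7–H. A cationic monovalent rhodium catalyst ([Rh(cod)2]BF4 with DTBM‑SEGPHOS) would insert into the formyl C–H bond of (2Z,6E)‑dienal A6, add Rh–H syn across C6=C7 and reductively eliminate to enone A7.
- Merits: the step is fully atom‑economical, the E geometry translates by syn addition into the correct C6/C7 relationship, and A7 needs only a favourable ketone reduction at C1, angeloylation, desilylation and acetylation. If the key step worked, this would be the shortest route of all, shorter than the chosen one.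
- Weak points: six‑membered ring closure by hydroacylation onto a trisubstituted alkene lacks precedent. Acyl rhodium hydrides from enals decarbonylate, hydrometalation of trisubstituted alkenes is slow, and the 2Z enal can isomerise to the 2E isomer, which cannot cyclise. Facial control relative to the existing C4 centre would rest on an untested ligand–substrate match.
- The chosen plan sets against the shorter count a key step and a ring‑opening that both have close precedent and a predictable stereochemical course.

Key step: step 9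

Assumption: 14, 15 and 16 are carried as mixtures at the enolisable centres C5 and C3 (and as keto–enol tautomers); both centres lose their stereochemical identity by 18.

## Route

Step 1
Reactants: 1 3-methylbut-2-enal; 2 allenylboronic acid pinacol ester
Product: 3 (4R)-6-methylhept-5-en-1-yn-4-ol
Conditions: (R)-TRIP (10 mol%), 4 Å MS, toluene, −20 °C; aq. NaHCO3
Reagents that add atoms: none
Why: Chiral phosphoric acid catalysed propargylation of an aldehyde with an allenylboronate through a closed six-membered transition state; the (R)-acid should direct the propargyl group to the Re face of 1, setting C9 as R. Enals are established substrates and only 1,2-addition is open.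

Step 2
Reactants: 3 (4R)-6-methylhept-5-en-1-yn-4-ol
Product: 4 triethyl{[(4R)-6-methylhept-5-en-1-yn-4-yl]oxy}silane
Conditions: TESCl, imidazole, CH2Cl2, 0 °C
Reagents that add atoms: chlorotriethylsilane, CC[Si](Cl)(CC)CC
Why: Standard silylation of a secondary alcohol; the triethylsilyl ether tolerates cuprate, amide base and borane and can later be cleaved beside the tert-butyldimethylsilyl ether at C1.

Step 3
Reactants: 4 triethyl{[(4R)-6-methylhept-5-en-1-yn-4-yl]oxy}silane; 5 methyl 4-chloro-4-oxobutanoate
Product: 6 methyl (8R)-10-methyl-4-oxo-8-[(triethylsilyl)oxy]undec-9-en-5-ynoate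
Conditions: PdCl2(PPh3)2 (2 mol%), CuI (4 mol%), Et3N, THF, rt
Reagents that add atoms: none
Why: Acyl Sonogashira coupling of a terminal alkyne with an acid chloride forms the C1–C6 bond and gives the ynone directly; ester and silyl ether are inert and the mild amine should not isomerise the ynone.

Step 4
Reactants: 6 methyl (8R)-10-methyl-4-oxo-8-[(triethylsilyl)oxy]undec-9-en-5-ynoate
Product: 7 methyl (4R,8R)-4-hydroxy-10-methyl-8-[(triethylsilyl)oxy]undec-9-en-5-ynoate
Conditions: Ru[(R,R)-TsDPEN](p-cymene) (1 mol%), i-PrOH, rt
Reagents that add atoms: none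
Why: Noyori asymmetric transfer hydrogenation of an alkynyl ketone; with the alkynyl group in the place of the aryl group of the usual model, the (R,R)-catalyst should give the (R)-propargylic alcohol, so C1 is set by the catalyst independently of C9. The base-free conditions avoid ynone isomerisation and lactonisation of the γ-hydroxy ester, which is silylated without delay.

Step 5
Reactants: 7 methyl (4R,8R)-4-hydroxy-10-methyl-8-[(triethylsilyl)oxy]undec-9-en-5-ynoate
Product: 8 methyl (4R,8R)-4-[(tert-butyldimethylsilyl)oxy]-10-methyl-8-[(triethylsilyl)oxy]undec-9-en-5-ynoate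
Conditions: TBSCl, imidazole, DMF, rt
Reagents that add atoms: tert-butylchlorodimethylsilane, CC(C)(C)[Si](C)(C)Cl
Why: Standard silylation; the bulky silyl ether at C1 blocks lactonisation, survives to the penultimate step and provides the steric bias used in the key step.

Step 6
Reactants: 8 methyl (4R,8R)-4-[(tert-butyldimethylsilyl)oxy]-10-methyl-8-[(triethylsilyl)oxy]undec-9-en-5-ynoate
Product: 9 methyl (4R,5Z,8R)-4-[(tert-butyldimethylsilyl)oxy]-10-methyl-8-[(triethylsilyl)oxy]undeca-5,9-dienoate
Conditions: H2 (1 atm), Pd/CaCO3–Pb(OAc)2, quinoline, EtOAc, rt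
Reagents that add atoms: none
Why: Lindlar semihydrogenation: syn delivery of H2 on the poisoned surface gives the Z alkene; the trisubstituted C10=C11 alkene is not reduced under these conditions.

Step 7
Reactants: 9 methyl (4R,5Z,8R)-4-[(tert-butyldimethylsilyl)oxy]-10-methyl-8-[(triethylsilyl)oxy]undeca-5,9-dienoate; 10 methyl acetate
Product: 11 methyl (6R,7Z,10R)-6-[(tert-butyldimethylsilyl)oxy]-12-methyl-3-oxo-10-[(triethylsilyl)oxy]trideca-7,11-dienoate
Conditions: 10, LiN(iPr)2 (3.5 equiv), THF, −78 °C; then 9, −78 → −30 °C; aq. NH4Cl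
Reagents that add atoms: none
Why: Crossed Claisen condensation of a lithium ester enolate with a methyl ester; the β-keto ester is deprotonated as it forms, which drives the reaction and prevents a second addition, hence the excess enolate.

Step 8
Reactants: 11 methyl (6R,7Z,10R)-6-[(tert-butyldimethylsilyl)oxy]-12-methyl-3-oxo-10-[(triethylsilyl)oxy]trideca-7,11-dienoate
Product: 12 methyl (6R,7Z,10R)-2-diazo-6-[(tert-butyldimethylsilyl)oxy]-12-methyl-3-oxo-10-[(triethylsilyl)oxy]trideca-7,11-dienoate
Conditions: p-ABSA, Et3N, MeCN, 0 °C → rt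
Reagents that add atoms: 4-acetamidobenzenesulfonyl azide, CC(=O)Nc1ccc(cc1)S(=O)(=O)N=[N+]=[N-]
Why: Regitz diazo transfer to an active methylene compound; no other position of 11 is acidic enough to react.

Step 9
Reactants: 12 methyl (6R,7Z,10R)-2-diazo-6-[(tert-butyldimethylsilyl)oxy]-12-methyl-3-oxo-10-[(triethylsilyl)oxy]trideca-7,11-dienoate
Product: 13 methyl (1R,5R,6R,7S)-5-[(tert-butyldimethylsilyl)oxy]-7-{(2R)-4-methyl-2-[(triethylsilyl)oxy]pent-3-en-1-yl}-2-oxobicyclo[4.1.0]heptane-1-carboxylate
Conditions: Cu(acac)2 (5 mol%), toluene, 110 °C, slow addition of 12 (final 0.01 M)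
Reagents that add atoms: none
Why: Cu(acac)2 is reduced by the diazo compound to the monovalent copper species that expels N2 from 12 and forms an electrophilic copper carbenoid at C5, which adds to C6=C7 in a concerted, asynchronous [2+1] step; this is the known intramolecular cyclopropanation of unsaturated α-diazo-β-keto esters. Ring A closes through the new C5–C6 bond in the exo mode (C5–C4–C3–C2–C1–C6, with C7 outside the six-membered ring), and the cyclopropane closes through C5–C7 in the same event, giving the cis-fused bicyclo[4.1.0]heptan-2-one. C7 relative to C6 follows from the retained Z geometry: C1 and C8 stay cis, so C8 ends endo. The alkene face, and with it C6, is set by C1: allylic 1,3-strain with C8 holds C1–H in the alkene plane, the C2 tether and the silyloxy group then lie on opposite faces, and the tethered carbenoid can only reach the face of C2, which leaves the silyloxy group anti to the cyclopropane. C5 becomes quaternary with the configuration forced by the cis ring fusion. The step needs alkene addition to beat 1,5 insertion into the ether-activated C1–H bond and addition to C10=C11; copper carbenoids strongly prefer alkene addition over C–H insertion, and the remote alkene could only close a ten-membered ring. Slow addition at high dilution suppresses carbene dimerisation.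

Step 10
Reactants: 13 methyl (1R,5R,6R,7S)-5-[(tert-butyldimethylsilyl)oxy]-7-{(2R)-4-methyl-2-[(triethylsilyl)oxy]pent-3-en-1-yl}-2-oxobicyclo[4.1.0]heptane-1-carboxylate
Product: 14 methyl (5R,6R)-5-[(tert-butyldimethylsilyl)oxy]-6-{(2R,4R)-6-methyl-4-[(triethylsilyl)oxy]hept-5-en-2-yl}-2-oxocyclohexane-1-carboxylate (C1 epimers and enol)
Conditions: Me2CuLi (from MeLi and CuI, 4 equiv), Et2O, −40 → 0 °C; aq. NH4Cl
Reagents that add atoms: lithium dimethylcuprate, [Li+].C[Cu-]C
Why: Homoconjugate addition of a cuprate to a cyclopropane activated by ketone and ester: SN2 attack at C7, whose backside is open while that of C6 is shielded by the ring and the C1 silyloxy group, breaks C5–C7 with inversion and releases the β-keto ester enolate. Inversion turns the endo arrangement into the 7R configuration of the target; C6 is untouched.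

Step 11
Reactants: 14 methyl (5R,6R)-5-[(tert-butyldimethylsilyl)oxy]-6-{(2R,4R)-6-methyl-4-[(triethylsilyl)oxy]hept-5-en-2-yl}-2-oxocyclohexane-1-carboxylate
Product: 15 methyl (5R,6R)-5-[(tert-butyldimethylsilyl)oxy]-3-methyl-6-{(2R,4R)-6-methyl-4-[(triethylsilyl)oxy]hept-5-en-2-yl}-2-oxocyclohexane-1-carboxylate (epimers at C1 and C3)
Conditions: LiN(iPr)2 (2.3 equiv), THF, −78 → 0 °C; MeI (1.1 equiv), −78 → 0 °C; aq. NH4Cl
Reagents that add atoms: iodomethane, CI
Why: γ-Alkylation of a β-keto ester dianion: the second deprotonation can only occur at C3 and the more reactive γ-carbanion is methylated while the ester keeps C5 blocked. The new C3 centre need not be controlled because C3 becomes sp2.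

Step 12
Reactants: 15 methyl (5R,6R)-5-[(tert-butyldimethylsilyl)oxy]-3-methyl-6-{(2R,4R)-6-methyl-4-[(triethylsilyl)oxy]hept-5-en-2-yl}-2-oxocyclohexane-1-carboxylate
Product: 16 (4R,5S)-4-[(tert-butyldimethylsilyl)oxy]-2-methyl-5-{(2R,4R)-6-methyl-4-[(triethylsilyl)oxy]hept-5-en-2-yl}cyclohexan-1-one (C2 epimers)
Conditions: LiCl, H2O, DMSO, 130 °C
Reagents that add atoms: none
Why: Krapcho dealkoxycarbonylation: chloride demethylates the ester and the β-keto carboxylate loses CO2 under neutral conditions; the temperature is kept as low as the reaction allows for the sake of the triethylsilyl ether.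

Step 13
Reactants: 16 (4R,5S)-4-[(tert-butyldimethylsilyl)oxy]-2-methyl-5-{(2R,4R)-6-methyl-4-[(triethylsilyl)oxy]hept-5-en-2-yl}cyclohexan-1-one
Product: 17 (4R,5S)-4-[(tert-butyldimethylsilyl)oxy]-2-methyl-5-{(2R,4R)-6-methyl-4-[(triethylsilyl)oxy]hept-5-en-2-yl}-1-[(trimethylsilyl)oxy]cyclohex-1-ene
Conditions: TMSCl, NaI, Et3N, MeCN, rt
Reagents that add atoms: chlorotrimethylsilane, C[Si](C)(C)Cl
Why: Equilibrating silylation with Me3SiI formed in the flask should give the more substituted, tetrasubstituted C3=C4 enol ether, as it does with 2-methylcyclohexanone; the C4=C5 isomer is further disfavoured by the C6 substituent.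

Step 14
Reactants: 17 (4R,5S)-4-[(tert-butyldimethylsilyl)oxy]-2-methyl-5-{(2R,4R)-6-methyl-4-[(triethylsilyl)oxy]hept-5-en-2-yl}-1-[(trimethylsilyl)oxy]cyclohex-1-ene
Product: 18 (4S,5S)-4-[(tert-butyldimethylsilyl)oxy]-2-methyl-5-{(2R,4R)-6-methyl-4-[(triethylsilyl)oxy]hept-5-en-2-yl}cyclohex-2-en-1-one
Conditions: Pd(OAc)2 (1.1 equiv), MeCN, rt
Reagents that add atoms: none
Why: Saegusa–Ito oxidation: the palladium enolate formed at C3 undergoes β-hydride elimination from C2 to give the endocyclic enone, as with 2-methylcyclohexanone; isolated alkenes and silyl ethers are inert and the reagent leaves as palladium metal.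

Step 15
Reactants: 18 (4S,5S)-4-[(tert-butyldimethylsilyl)oxy]-2-methyl-5-{(2R,4R)-6-methyl-4-[(triethylsilyl)oxy]hept-5-en-2-yl}cyclohex-2-en-1-one
Product: 19 (1R,4S,5S)-4-[(tert-butyldimethylsilyl)oxy]-2-methyl-5-{(2R,4R)-6-methyl-4-[(triethylsilyl)oxy]hept-5-en-2-yl}cyclohex-2-en-1-ol
Conditions: (S)-2-methyl-CBS-oxazaborolidine (0.3 equiv), catecholborane, toluene, −78 °C
Reagents that add atoms: none
Why: Corey–Bakshi–Shibata reduction: with the α-methylalkenyl side as the large and the C5 methylene as the small substituent, the (S)-oxazaborolidine should deliver hydride to the face that gives the 4R carbinol, cis to C1–O and trans to the chain. Catecholborane reduces only in the 1,2 sense and does not hydroborate the alkenes at −78 °C; the catalyst must override the ring's preference for axial attack.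

Step 16
Reactants: 19 (1R,4S,5S)-4-[(tert-butyldimethylsilyl)oxy]-2-methyl-5-{(2R,4R)-6-methyl-4-[(triethylsilyl)oxy]hept-5-en-2-yl}cyclohex-2-en-1-ol
Product: 20 (1R,4S,5S)-4-[(tert-butyldimethylsilyl)oxy]-5-[(2R,4R)-4-hydroxy-6-methylhept-5-en-2-yl]-2-methylcyclohex-2-en-1-ol
Conditions: HF·pyridine, pyridine, THF, 0 °C
Reagents that add atoms: none
Why: Buffered fluoride cleaves the triethylsilyl ether much faster than the hindered secondary tert-butyldimethylsilyl ether; the pyridine buffer keeps both allylic alcohols from ionising.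

Step 17
Reactants: 20 (1R,4S,5S)-4-[(tert-butyldimethylsilyl)oxy]-5-[(2R,4R)-4-hydroxy-6-methylhept-5-en-2-yl]-2-methylcyclohex-2-en-1-ol
Product: 21 (1R,4S,5S)-5-[(2R,4R)-4-acetoxy-6-methylhept-5-en-2-yl]-4-[(tert-butyldimethylsilyl)oxy]-2-methylcyclohex-2-en-1-yl acetate
Conditions: Ac2O, pyridine, DMAP (cat.), CH2Cl2, 0 °C → rt
Reagents that add atoms: acetic anhydride, CC(=O)OC(C)=O
Why: DMAP-catalysed acetylation of two secondary allylic alcohols installs both acetates in one operation with retention at C4 and C9.

Step 18
Reactants: 21 (1R,4S,5S)-5-[(2R,4R)-4-acetoxy-6-methylhept-5-en-2-yl]-4-[(tert-butyldimethylsilyl)oxy]-2-methylcyclohex-2-en-1-yl acetate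
Product: 22 (1R,4S,5S)-5-[(2R,4R)-4-acetoxy-6-methylhept-5-en-2-yl]-4-hydroxy-2-methylcyclohex-2-en-1-yl acetate
Conditions: HF·pyridine, THF, 0 °C → rt
Reagents that add atoms: none
Why: Fluoride desilylation under mildly acidic conditions, in which acetates neither hydrolyse nor migrate.

Step 19
Reactants: 22 (1R,4S,5S)-5-[(2R,4R)-4-acetoxy-6-methylhept-5-en-2-yl]-4-hydroxy-2-methylcyclohex-2-en-1-yl acetate; 23 angelic acid
Product: 25 (1S,4R,6S)-4-acetoxy-6-[(2R,4R)-4-acetoxy-6-methylhept-5-en-2-yl]-3-methylcyclohex-2-en-1-yl (2Z)-2-methylbut-2-enoate (target), via angelic 2,4,6-trichlorobenzoic anhydride 24 (not isolated)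
Conditions: 23, 2,4,6-trichlorobenzoyl chloride, Et3N, toluene, rt; then 22, 80 °C
Reagents that add atoms: none
Why: Yamaguchi-type mixed anhydride esterification: the alcohol attacks the less hindered angeloyl carbonyl of 24 without a nucleophilic catalyst, conditions known to acylate hindered alcohols without Z to E isomerisation. Placing this step last spares the angelate every other reagent.

## Compound list

1 | 3-methylbut-2-enal | CC(C)=CC=O | starting material
2 | allenylboronic acid pinacol ester | C=C=CB1OC(C)(C)C(C)(C)O1 | starting material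
3 | (4R)-6-methylhept-5-en-1-yn-4-ol | C#CC[C@@H](O)C=C(C)C | intermediate
4 | triethyl{[(4R)-6-methylhept-5-en-1-yn-4-yl]oxy}silane | C#CC[C@@H](O[Si](CC)(CC)CC)C=C(C)C | intermediate
5 | methyl 4-chloro-4-oxobutanoate | COC(=O)CCC(Cl)=O | starting material
6 | methyl (8R)-10-methyl-4-oxo-8-[(triethylsilyl)oxy]undec-9-en-5-ynoate | COC(=O)CCC(=O)C#CC[C@@H](O[Si](CC)(CC)CC)C=C(C)C | intermediate
7 | methyl (4R,8R)-4-hydroxy-10-methyl-8-[(triethylsilyl)oxy]undec-9-en-5-ynoate | COC(=O)CC[C@@H](O)C#CC[C@@H](O[Si](CC)(CC)CC)C=C(C)C | intermediate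
8 | methyl (4R,8R)-4-[(tert-butyldimethylsilyl)oxy]-10-methyl-8-[(triethylsilyl)oxy]undec-9-en-5-ynoate | COC(=O)CC[C@@H](O[Si](C)(C)C(C)(C)C)C#CC[C@@H](O[Si](CC)(CC)CC)C=C(C)C | intermediate
9 | methyl (4R,5Z,8R)-4-[(tert-butyldimethylsilyl)oxy]-10-methyl-8-[(triethylsilyl)oxy]undeca-5,9-dienoate | COC(=O)CC[C@@H](O[Si](C)(C)C(C)(C)C)/C=C\C[C@@H](O[Si](CC)(CC)CC)C=C(C)C | intermediate
10 | methyl acetate | COC(C)=O | starting material
11 | methyl (6R,7Z,10R)-6-[(tert-butyldimethylsilyl)oxy]-12-methyl-3-oxo-10-[(triethylsilyl)oxy]trideca-7,11-dienoate | COC(=O)CC(=O)CC[C@@H](O[Si](C)(C)C(C)(C)C)/C=C\C[C@@H](O[Si](CC)(CC)CC)C=C(C)C | intermediate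
12 | methyl (6R,7Z,10R)-2-diazo-6-[(tert-butyldimethylsilyl)oxy]-12-methyl-3-oxo-10-[(triethylsilyl)oxy]trideca-7,11-dienoate | COC(=O)C(=[N+]=[N-])C(=O)CC[C@@H](O[Si](C)(C)C(C)(C)C)/C=C\C[C@@H](O[Si](CC)(CC)CC)C=C(C)C | intermediate
13 | methyl (1R,5R,6R,7S)-5-[(tert-butyldimethylsilyl)oxy]-7-{(2R)-4-methyl-2-[(triethylsilyl)oxy]pent-3-en-1-yl}-2-oxobicyclo[4.1.0]heptane-1-carboxylate | COC(=O)[C@@]12C(=O)CC[C@@H](O[Si](C)(C)C(C)(C)C)[C@@H]1[C@@H]2C[C@@H](O[Si](CC)(CC)CC)C=C(C)C | intermediate
14 | methyl (5R,6R)-5-[(tert-butyldimethylsilyl)oxy]-6-{(2R,4R)-6-methyl-4-[(triethylsilyl)oxy]hept-5-en-2-yl}-2-oxocyclohexane-1-carboxylate (C1 epimers) | COC(=O)C1C(=O)CC[C@@H](O[Si](C)(C)C(C)(C)C)[C@@H]1[C@H](C)C[C@@H](O[Si](CC)(CC)CC)C=C(C)C | intermediate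
15 | methyl (5R,6R)-5-[(tert-butyldimethylsilyl)oxy]-3-methyl-6-{(2R,4R)-6-methyl-4-[(triethylsilyl)oxy]hept-5-en-2-yl}-2-oxocyclohexane-1-carboxylate (C1 and C3 epimers) | COC(=O)C1C(=O)C(C)C[C@@H](O[Si](C)(C)C(C)(C)C)[C@@H]1[C@H](C)C[C@@H](O[Si](CC)(CC)CC)C=C(C)C | intermediate
16 | (4R,5S)-4-[(tert-butyldimethylsilyl)oxy]-2-methyl-5-{(2R,4R)-6-methyl-4-[(triethylsilyl)oxy]hept-5-en-2-yl}cyclohexan-1-one (C2 epimers) | C1C(=O)C(C)C[C@@H](O[Si](C)(C)C(C)(C)C)[C@@H]1[C@H](C)C[C@@H](O[Si](CC)(CC)CC)C=C(C)C | intermediate
17 | (4R,5S)-4-[(tert-butyldimethylsilyl)oxy]-2-methyl-5-{(2R,4R)-6-methyl-4-[(triethylsilyl)oxy]hept-5-en-2-yl}-1-[(trimethylsilyl)oxy]cyclohex-1-ene | C1C(O[Si](C)(C)C)=C(C)C[C@@H](O[Si](C)(C)C(C)(C)C)[C@@H]1[C@H](C)C[C@@H](O[Si](CC)(CC)CC)C=C(C)C | intermediate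
18 | (4S,5S)-4-[(tert-butyldimethylsilyl)oxy]-2-methyl-5-{(2R,4R)-6-methyl-4-[(triethylsilyl)oxy]hept-5-en-2-yl}cyclohex-2-en-1-one | C1C(=O)C(C)=C[C@@H](O[Si](C)(C)C(C)(C)C)[C@@H]1[C@H](C)C[C@@H](O[Si](CC)(CC)CC)C=C(C)C | intermediate
19 | (1R,4S,5S)-4-[(tert-butyldimethylsilyl)oxy]-2-methyl-5-{(2R,4R)-6-methyl-4-[(triethylsilyl)oxy]hept-5-en-2-yl}cyclohex-2-en-1-ol | C1[C@@H](O)C(C)=C[C@@H](O[Si](C)(C)C(C)(C)C)[C@@H]1[C@H](C)C[C@@H](O[Si](CC)(CC)CC)C=C(C)C | intermediate
20 | (1R,4S,5S)-4-[(tert-butyldimethylsilyl)oxy]-5-[(2R,4R)-4-hydroxy-6-methylhept-5-en-2-yl]-2-methylcyclohex-2-en-1-ol | C1[C@@H](O)C(C)=C[C@@H](O[Si](C)(C)C(C)(C)C)[C@@H]1[C@H](C)C[C@@H](O)C=C(C)C | intermediate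
21 | (1R,4S,5S)-5-[(2R,4R)-4-acetoxy-6-methylhept-5-en-2-yl]-4-[(tert-butyldimethylsilyl)oxy]-2-methylcyclohex-2-en-1-yl acetate | C1[C@@H](OC(C)=O)C(C)=C[C@@H](O[Si](C)(C)C(C)(C)C)[C@@H]1[C@H](C)C[C@@H](OC(C)=O)C=C(C)C | intermediate
22 | (1R,4S,5S)-5-[(2R,4R)-4-acetoxy-6-methylhept-5-en-2-yl]-4-hydroxy-2-methylcyclohex-2-en-1-yl acetate | C1[C@@H](OC(C)=O)C(C)=C[C@@H](O)[C@@H]1[C@H](C)C[C@@H](OC(C)=O)C=C(C)C | intermediate
23 | angelic acid, (2Z)-2-methylbut-2-enoic acid | C/C=C(/C)C(O)=O | starting material
24 | angelic 2,4,6-trichlorobenzoic anhydride | C/C=C(/C)C(=O)OC(=O)c1c(Cl)cc(Cl)cc1Cl | intermediate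
25 | (1S,4R,6S)-4-acetoxy-6-[(2R,4R)-4-acetoxy-6-methylhept-5-en-2-yl]-3-methylcyclohex-2-en-1-yl (2Z)-2-methylbut-2-enoate | C/C=C(/C)C(=O)O[C@@H]1C=C(C)[C@H](OC(C)=O)C[C@H]1[C@H](C)C[C@H](C=C(C)C)OC(C)=O | target

## Step count and least certain steps

Total: 19 steps. Longest linear sequence: 19 steps (1 to 25); the route is fully linear, with 2, 5, 10 and 23 entering as commercial reagents.

**Step 9 (key step).** The most likely failure is insertion of the carbenoid into the C1–H bond, which is activated by the ether oxygen and the alkene and lies at the favoured 1,5 distance. Less likely is addition to the alkene face syn to the silyloxy group, if the allylic strain bias is weaker than assumed. Fallback, from 11 back to 13: 11 is treated with PhI(OAc)2 and KOH in MeOH to give the phenyliodonium ylide of 11 F1, which with catalytic CuCl in CH2Cl2 should cyclise to 13. Such ylides cyclopropanate tethered alkenes through an iodonium/metallacycle pathway that shows little C–H insertion, and no diazo compound is handled.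

**Step 15.** The reduction is mismatched: the half-chair enone prefers axial hydride attack, which places the hydroxyl cis to the C6 chain, so poor facial selectivity is the danger. Fallback, from 18 back to 19: Luche reduction (NaBH4, CeCl3·7H2O, MeOH, −78 °C) follows the ring's own preference and should give the C4-epimeric alcohol F7. Mitsunobu inversion with 4-nitrobenzoic acid (PPh3, DIAD, THF) gives the 4-nitrobenzoate F8 with the 4R configuration, and K2CO3 in MeOH releases 19.

**Step 13.** Enolisation may go partly towards C5, the kinetic direction, which after oxidation would place the double bond at C5=C6. Fallback, from 15 back to 18, using the ester to fix the site: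
- the dianion of 15 (LiN(iPr)2, THF) is sulfenylated with PhSSPh at C3 to give the 3-phenylsulfanyl β-keto ester F4;
- Krapcho dealkoxycarbonylation (LiCl, H2O, DMSO) gives the 2-methyl-2-phenylsulfanyl ketone F5;
- NaIO4 in aqueous MeOH gives the sulfoxide F6;
- warming F6 in toluene over CaCO3 effects syn elimination towards C2 and gives 18.

**Step 19.** The angeloyl group may isomerise from Z to E through reversible conjugate addition of chloride or amine at 80 °C, and the hindered C1–OH may acylate incompletely. Fallback, from 22 to 25, building the Z double bond on the ester: 22 is esterified with 2-[bis(2,2,2-trifluoroethoxy)phosphoryl]propanoic acid (DCC, DMAP, CH2Cl2) to give the phosphonopropanoate F9. Still–Gennari olefination of F9 with acetaldehyde (KN(SiMe3)2, 18-crown-6, THF, −78 °C) should give 25 directly; the phosphonate C–H is far more acidic than the acetate C–H.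

**Step 1.** Enantioselectivity may be insufficient with this β,β-disubstituted enal, whose small formyl environment differs from the aryl aldehydes on which the catalyst is best tested. Fallback, from 1 back to 3: Barbier propargylation of 1 with propargyl bromide and Zn dust in THF gives racemic 6-methylhept-5-en-1-yn-4-ol F2. Sharpless kinetic resolution (Ti(OiPr)4, L-(+)-diisopropyl tartrate, t-BuOOH, 4 Å MS, CH2Cl2, −20 °C) should consume the S enantiomer as the epoxy alcohol F3 and leave 3, at the cost of more than half of the material.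

## Further compounds

F1 | step 9 | methyl (6R,7Z,10R)-6-[(tert-butyldimethylsilyl)oxy]-12-methyl-3-oxo-2-(phenyl-λ3-iodanylidene)-10-[(triethylsilyl)oxy]trideca-7,11-dienoate | COC(=O)[C-]([I+]c1ccccc1)C(=O)CC[C@@H](O[Si](C)(C)C(C)(C)C)/C=C\C[C@@H](O[Si](CC)(CC)CC)C=C(C)C
F2 | step 1 | racemic 6-methylhept-5-en-1-yn-4-ol | C#CCC(O)C=C(C)C
F3 | step 1 | (1S)-1-[(2R)-3,3-dimethyloxiran-2-yl]but-3-yn-1-ol | C#CC[C@H](O)[C@H]1OC1(C)C
F4 | step 13 | methyl (5R,6R)-5-[(tert-butyldimethylsilyl)oxy]-3-methyl-6-{(2R,4R)-6-methyl-4-[(triethylsilyl)oxy]hept-5-en-2-yl}-2-oxo-3-(phenylsulfanyl)cyclohexane-1-carboxylate | COC(=O)C1C(=O)C(C)(Sc2ccccc2)C[C@@H](O[Si](C)(C)C(C)(C)C)[C@@H]1[C@H](C)C[C@@H](O[Si](CC)(CC)CC)C=C(C)C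
F5 | step 13 | (4R,5S)-4-[(tert-butyldimethylsilyl)oxy]-2-methyl-5-{(2R,4R)-6-methyl-4-[(triethylsilyl)oxy]hept-5-en-2-yl}-2-(phenylsulfanyl)cyclohexan-1-one | C1C(=O)C(C)(Sc2ccccc2)C[C@@H](O[Si](C)(C)C(C)(C)C)[C@@H]1[C@H](C)C[C@@H](O[Si](CC)(CC)CC)C=C(C)C
F6 | step 13 | (4R,5S)-4-[(tert-butyldimethylsilyl)oxy]-2-methyl-5-{(2R,4R)-6-methyl-4-[(triethylsilyl)oxy]hept-5-en-2-yl}-2-(phenylsulfinyl)cyclohexan-1-one | C1C(=O)C(C)(S(=O)c2ccccc2)C[C@@H](O[Si](C)(C)C(C)(C)C)[C@@H]1[C@H](C)C[C@@H](O[Si](CC)(CC)CC)C=C(C)C
F7 | step 15 | (1S,4S,5S)-4-[(tert-butyldimethylsilyl)oxy]-2-methyl-5-{(2R,4R)-6-methyl-4-[(triethylsilyl)oxy]hept-5-en-2-yl}cyclohex-2-en-1-ol | C1[C@H](O)C(C)=C[C@@H](O[Si](C)(C)C(C)(C)C)[C@@H]1[C@H](C)C[C@@H](O[Si](CC)(CC)CC)C=C(C)C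
F8 | step 15 | (1R,4S,5S)-4-[(tert-butyldimethylsilyl)oxy]-2-methyl-5-{(2R,4R)-6-methyl-4-[(triethylsilyl)oxy]hept-5-en-2-yl}cyclohex-2-en-1-yl 4-nitrobenzoate | C1[C@@H](OC(=O)c2ccc(cc2)[N+](=O)[O-])C(C)=C[C@@H](O[Si](C)(C)C(C)(C)C)[C@@H]1[C@H](C)C[C@@H](O[Si](CC)(CC)CC)C=C(C)C
F9 | step 19 | (1S,4R,6S)-4-acetoxy-6-[(2R,4R)-4-acetoxy-6-methylhept-5-en-2-yl]-3-methylcyclohex-2-en-1-yl 2-[bis(2,2,2-trifluoroethoxy)phosphoryl]propanoate | CC(C(=O)O[C@@H]1C=C(C)[C@H](OC(C)=O)C[C@H]1[C@H](C)C[C@H](C=C(C)C)OC(C)=O)P(=O)(OCC(F)(F)F)OCC(F)(F)F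
A1 | alternative 1 | (4R,6R)-4-methyl-6-(2-methylprop-1-en-1-yl)oxan-2-one | O=C1C[C@H](C)C[C@H](C=C(C)C)O1
A2 | alternative 1 | but-3-en-2-one | CC(=O)C=C
A3 | alternative 1 | (4S)-4-[(2R,4R)-4-hydroxy-6-methylhept-5-en-2-yl]cyclohexane-1,3-dione | O=C1CC(=O)CC[C@H]1[C@H](C)C[C@H](C=C(C)C)O
A4 | alternative 2 | acyclic diene with (E)-propenyl carbinol at C1, isopropenyl tert-butyldimethylsilyl ether at C4 and C9 acetate | C/C=C/[C@@H](O)[C@@H](C[C@@H](O[Si](C)(C)C(C)(C)C)C(C)=C)[C@H](C)C[C@H](C=C(C)C)OC(C)=O
A5 | alternative 2 | ring A allylic alcohol with C4 tert-butyldimethylsilyl ether and C9 acetate | O[C@@H]1C=C(C)[C@H](O[Si](C)(C)C(C)(C)C)C[C@H]1[C@H](C)C[C@H](C=C(C)C)OC(C)=O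
A6 | alternative 3 | (2Z,6E)-dienal with C4 tert-butyldimethylsilyl ether and C9 acetate | O=C/C=C(/C)[C@H](O[Si](C)(C)C(C)(C)C)C/C=C(\C)C[C@H](C=C(C)C)OC(C)=O
A7 | alternative 3 | ring A enone with C1 ketone, C4 tert-butyldimethylsilyl ether and C9 acetate | O=C1C=C(C)[C@H](O[Si](C)(C)C(C)(C)C)C[C@H]1[C@H](C)C[C@H](C=C(C)C)OC(C)=O
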